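The pyranone ring C is opened at O1–C2 and C4–C4a, which maps C2–C3(aryl)–C4 onto a 2-arylacrolein and ring A onto a phenol whose only unsubstituted ortho carbon is the future C4a (the other ortho carbon, C8, already carries oxygen). A boronic-acid-templated phenol–enal condensation then forms C4–C4a, and the resulting o-quinone methide closes O1–C2 by oxa-6π electrocyclisation, so ring C with the B ring at C3 arises in one operation. The precursors are 2,3-bis(benzyloxy)-4-methoxyphenol and 2-[3-(benzyloxy)-4,5-dimethoxyphenyl]acrylaldehyde; the C4 carbonyl is installed afterwards by hydroboration–oxidation and dehydrogenation, and hydrogenolysis frees the three phenols.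

Key step: step 6

Assumption: the target has no stereocentre and no stereogenic axis, so "single enantiomer" is read as the one achiral compound drawn. The stereocentres of intermediates 9, 13, 16, 17 and 18 are racemic and are all erased by step 9.

Step 1
Reactants: 1 2,3-dihydroxy-4-methoxybenzaldehyde
Product: 2 2,3-bis(benzyloxy)-4-methoxybenzaldehyde
Conditions: BnBr (2.5 equiv), K2CO3, DMF, 60 °C
Reagents that add atoms: benzyl bromide, BrCc1ccccc1
Why: Williamson ether synthesis; both phenoxides are benzylated, and warming overcomes the hydrogen bond between the 2-OH and the aldehyde.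

Step 2
Reactants: 2 2,3-bis(benzyloxy)-4-methoxybenzaldehyde
Product: 4 2,3-bis(benzyloxy)-4-methoxyphenol, via aryl formate 3 (not isolated)
Conditions: mCPBA, CH2Cl2, 0 °C to rt; aq Na2S2O3/NaHCO3 wash; then K2CO3 (cat.), MeOH, rt, Ar
Reagents that add atoms: mCPBA, O=C(OO)c1cccc(Cl)c1
Why: Baeyer–Villiger (Dakin-type) oxidation, in which the aryl group carrying ortho and para oxygen donors migrates in the Criegee intermediate to give formate 3, which is then methanolysed to the phenol under argon to protect the oxidation-prone hydroquinone monoether.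

Step 3
Reactants: 5 3-hydroxy-4,5-dimethoxybenzaldehyde
Product: 6 3-(benzyloxy)-4,5-dimethoxybenzaldehyde
Conditions: BnBr, K2CO3, DMF, rt
Reagents that add atoms: benzyl bromide, BrCc1ccccc1
Why: Williamson ether synthesis on the single free phenol.

Step 4
Reactants: 6 3-(benzyloxy)-4,5-dimethoxybenzaldehyde
Product: 8 2-[3-(benzyloxy)-4,5-dimethoxyphenyl]acetaldehyde, via enol ether 7 (not isolated)
Conditions: Ph3P(CH2OMe)Cl, KOtBu, THF, 0 °C to rt; then 2 M aq HCl, THF, 50 °C
Reagents that add atoms: (methoxymethyl)triphenylphosphonium chloride, COC[P+](c1ccccc1)(c1ccccc1)c1ccccc1.[Cl-]; water, O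
Why: Wittig olefination of the non-enolisable aldehyde with the methoxymethylene ylide gives enol ether 7 (E/Z immaterial), and acid hydrolysis of the crude enol ether should give the one-carbon homologated aldehyde.

Step 5
Reactants: 8 2-[3-(benzyloxy)-4,5-dimethoxyphenyl]acetaldehyde
Product: 10 2-[3-(benzyloxy)-4,5-dimethoxyphenyl]acrylaldehyde, via Mannich base 9 (not isolated)
Conditions: Me2N=CH2 I (Eschenmoser's salt), Et3N, CH2Cl2, rt; product kept cold and used at once
Reagents that add atoms: Eschenmoser's salt (N,N-dimethylmethyleneiminium iodide), C=[N+](C)C.[I-]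
Why: Mannich reaction of the enol of 8 with the preformed iminium ion, followed by E1cB loss of dimethylamine from 9 (α-methylenation), which the acidic benzylic α-hydrogen and the conjugation gained make easy.

Step 6
Reactants: 4 2,3-bis(benzyloxy)-4-methoxyphenol; 10 2-[3-(benzyloxy)-4,5-dimethoxyphenyl]acrylaldehyde; 11 phenylboronic acid
Product: 15 7,8-bis(benzyloxy)-3-[3-(benzyloxy)-4,5-dimethoxyphenyl]-6-methoxy-2H-chromene, via aryl phenylboronate 12 (not isolated), via benzodioxaborin 13 (not isolated), via o-quinone methide 14 (not isolated)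
Conditions: PhB(OH)2 (1.1 equiv), EtCO2H (cat.), PhMe, reflux, Dean–Stark, Ar; 10 (1.5 equiv) added slowly
Reagents that add atoms: none
Why: Phenol 4 and phenylboronic acid condense to aryl boronate 12, whose boron binds the carbonyl of enal 10 and delivers the carbonyl carbon to the only open ortho carbon through a six-membered cyclic transition state (C4–C4a), giving benzodioxaborin 13 after rearomatisation. At reflux 13 expels PhB=O in a retro-hetero-[4+2] fragmentation to the vinyl o-quinone methide 14, whose 1-oxatriene O1=C8a–C4a=C4–C3=C2 closes thermally by a disrotatory oxa-6π electrocyclisation (O1–C2), regaining the aromaticity of ring A. The closest known reaction type is the arylboronic-acid-mediated condensation of phenols with α,β-unsaturated aldehydes to 2H-chromenes. The single ring formed, pyran ring C, is closed pericyclically at the terminal CH2 of the enal, so the aryl group on the enal α-carbon ends up at C3. No stereocentre remains, since C2 is CH2 and the sp3 C4 of 13 becomes sp2. The step needs C-alkylation by the carbonyl carbon at the ortho position instead of conjugate addition or O-alkylation: the boron tether enforces 1,2-delivery, and because C2 of the phenol carries OBn and C4 carries OMe, C6 (the future C4a) is the only site the tether can reach.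

Step 7
Reactants: 15 7,8-bis(benzyloxy)-3-[3-(benzyloxy)-4,5-dimethoxyphenyl]-6-methoxy-2H-chromene
Product: 17 trans-(3RS,4SR)-7,8-bis(benzyloxy)-3-[3-(benzyloxy)-4,5-dimethoxyphenyl]-6-methoxychroman-4-ol, via C4-alkylborane 16 (not isolated)
Conditions: BH3·THF, THF, 0 °C to rt; then 3 M aq NaOH, 30% H2O2, 0 °C to rt
Reagents that add atoms: hydrogen peroxide, OO
Why: Brown hydroboration–oxidation; syn addition puts boron on the less substituted C4 and hydrogen on the aryl-bearing C3, and oxidation with retention should give the trans 4-alcohol, whose two racemic stereocentres (set by the syn addition) are removed in steps 8 and 9.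

Step 8
Reactants: 17 trans-(3RS,4SR)-7,8-bis(benzyloxy)-3-[3-(benzyloxy)-4,5-dimethoxyphenyl]-6-methoxychroman-4-ol
Product: 18 7,8-bis(benzyloxy)-3-[3-(benzyloxy)-4,5-dimethoxyphenyl]-6-methoxychroman-4-one (racemic isoflavanone)
Conditions: Dess–Martin periodinane, CH2Cl2, 0 °C to rt
Reagents that add atoms: none
Why: Dess–Martin oxidation of the secondary benzylic alcohol to the ketone under mild conditions that leave the benzyl ethers and the electron-rich rings untouched.

Step 9
Reactants: 18 7,8-bis(benzyloxy)-3-[3-(benzyloxy)-4,5-dimethoxyphenyl]-6-methoxychroman-4-one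
Product: 19 7,8-bis(benzyloxy)-3-[3-(benzyloxy)-4,5-dimethoxyphenyl]-6-methoxy-4H-chromen-4-one
Conditions: DDQ (1.5 equiv), 1,4-dioxane, reflux
Reagents that add atoms: none
Why: DDQ dehydrogenation of an isoflavanone to the isoflavone through its enol, driven by formation of the conjugated 4-pyranone; it removes the last stereocentre.

Step 10
Reactants: 19 7,8-bis(benzyloxy)-3-[3-(benzyloxy)-4,5-dimethoxyphenyl]-6-methoxy-4H-chromen-4-one
Product: 20 7,8-dihydroxy-3-(3-hydroxy-4,5-dimethoxyphenyl)-6-methoxy-4H-chromen-4-one (target)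
Conditions: H2 (1 atm), 10% Pd/C, EtOAc–MeOH, rt; stopped at full debenzylation, worked up under Ar
Reagents that add atoms: none
Why: Catalytic hydrogenolysis cleaves the three benzyl aryl ethers, while the methyl ethers and the chromone C2=C3 bond should survive at one atmosphere and room temperature.

Compound list
1 | 2,3-dihydroxy-4-methoxybenzaldehyde | COc1ccc(C=O)c(O)c1O | starting material
2 | 2,3-bis(benzyloxy)-4-methoxybenzaldehyde | COc1ccc(C=O)c(OCc2ccccc2)c1OCc1ccccc1 | intermediate
3 | 2,3-bis(benzyloxy)-4-methoxyphenyl formate (not isolated) | COc1ccc(OC=O)c(OCc2ccccc2)c1OCc1ccccc1 | intermediate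
4 | 2,3-bis(benzyloxy)-4-methoxyphenol | COc1ccc(O)c(OCc2ccccc2)c1OCc1ccccc1 | intermediate
5 | 3-hydroxy-4,5-dimethoxybenzaldehyde | COc1cc(C=O)cc(O)c1OC | starting material
6 | 3-(benzyloxy)-4,5-dimethoxybenzaldehyde | COc1cc(C=O)cc(OCc2ccccc2)c1OC | intermediate
7 | 1-(benzyloxy)-2,3-dimethoxy-5-(2-methoxyvinyl)benzene, E/Z mixture (not isolated) | COC=Cc1cc(OC)c(OC)c(OCc2ccccc2)c1 | intermediate
8 | 2-[3-(benzyloxy)-4,5-dimethoxyphenyl]acetaldehyde | COc1cc(CC=O)cc(OCc2ccccc2)c1OC | intermediate
9 | 2-[3-(benzyloxy)-4,5-dimethoxyphenyl]-3-(dimethylamino)propanal, racemic (not isolated) | CN(C)CC(C=O)c1cc(OC)c(OC)c(OCc2ccccc2)c1 | intermediate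
10 | 2-[3-(benzyloxy)-4,5-dimethoxyphenyl]acrylaldehyde | COc1cc(C(=C)C=O)cc(OCc2ccccc2)c1OC | intermediate
11 | phenylboronic acid | OB(O)c1ccccc1 | starting material
12 | 2,3-bis(benzyloxy)-4-methoxyphenyl hydrogen phenylboronate (not isolated) | COc1ccc(OB(O)c2ccccc2)c(OCc2ccccc2)c1OCc1ccccc1 | intermediate
13 | 7,8-bis(benzyloxy)-4-{1-[3-(benzyloxy)-4,5-dimethoxyphenyl]vinyl}-6-methoxy-2-phenyl-4H-1,3,2-benzodioxaborin, racemic (not isolated) | C=C(c1cc(OC)c(OC)c(OCc2ccccc2)c1)C1OB(c2ccccc2)Oc2c1cc(OC)c(OCc1ccccc1)c2OCc1ccccc1 | intermediate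
14 | (6Z)-2,3-bis(benzyloxy)-6-{2-[3-(benzyloxy)-4,5-dimethoxyphenyl]prop-2-en-1-ylidene}-4-methoxycyclohexa-2,4-dien-1-one (not isolated) | O=C1C(OCc2ccccc2)=C(OCc2ccccc2)C(OC)=C/C1=C/C(=C)c1cc(OC)c(OC)c(OCc2ccccc2)c1 | intermediate
15 | 7,8-bis(benzyloxy)-3-[3-(benzyloxy)-4,5-dimethoxyphenyl]-6-methoxy-2H-chromene | COc1cc2C=C(c3cc(OC)c(OC)c(OCc4ccccc4)c3)COc2c(OCc2ccccc2)c1OCc1ccccc1 | intermediate
16 | trans-{7,8-bis(benzyloxy)-3-[3-(benzyloxy)-4,5-dimethoxyphenyl]-6-methoxychroman-4-yl}borane, racemic, written as the monoalkylborane (not isolated) | B[C@@H]1[C@@H](c2cc(OC)c(OC)c(OCc3ccccc3)c2)COc2c1cc(OC)c(OCc1ccccc1)c2OCc1ccccc1 | intermediate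
17 | trans-(3RS,4SR)-7,8-bis(benzyloxy)-3-[3-(benzyloxy)-4,5-dimethoxyphenyl]-6-methoxychroman-4-ol, racemic (one enantiomer drawn) | O[C@@H]1[C@@H](c2cc(OC)c(OC)c(OCc3ccccc3)c2)COc2c1cc(OC)c(OCc1ccccc1)c2OCc1ccccc1 | intermediate
18 | 7,8-bis(benzyloxy)-3-[3-(benzyloxy)-4,5-dimethoxyphenyl]-6-methoxychroman-4-one, racemic | O=C1C(c2cc(OC)c(OC)c(OCc3ccccc3)c2)COc2c1cc(OC)c(OCc1ccccc1)c2OCc1ccccc1 | intermediate
19 | 7,8-bis(benzyloxy)-3-[3-(benzyloxy)-4,5-dimethoxyphenyl]-6-methoxy-4H-chromen-4-one | COc1cc2c(=O)c(-c3cc(OC)c(OC)c(OCc4ccccc4)c3)coc2c(OCc2ccccc2)c1OCc1ccccc1 | intermediate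
20 | 7,8-dihydroxy-3-(3-hydroxy-4,5-dimethoxyphenyl)-6-methoxy-4H-chromen-4-one | COc1cc2c(=O)c(-c3cc(O)c(OC)c(OC)c3)coc2c(O)c1O | target

Total step count: 10. Longest linear sequence: 8 steps (steps 3, 4, 5, 6, 7, 8, 9, 10, from 5 to 20); the phenol branch (steps 1 and 2) joins at step 6.

Steps most likely to fail

Step 6. The 2-arylacrolein may be lost to hetero-Diels–Alder self-dimerisation, polymerisation or acid-promoted conjugate addition faster than the boron-templated ortho condensation takes place, and the hydroquinone-type phenol may oxidise at reflux. The fallback sets out from 4 and 8, builds ring C through a coumarin and comes back at 15. Ortho-formylation of 4 (MgCl2, Et3N, paraformaldehyde, MeCN, reflux) should give 3,4-bis(benzyloxy)-2-hydroxy-5-methoxybenzaldehyde F1. Pinnick oxidation of 8 (NaClO2, NaH2PO4, 2-methyl-2-butene, tBuOH–H2O) should give 2-[3-(benzyloxy)-4,5-dimethoxyphenyl]acetic acid F2. Perkin–Oglialoro condensation of the two (Ac2O, Et3N, 110 °C) should give the 3-arylcoumarin 7,8-bis(benzyloxy)-3-[3-(benzyloxy)-4,5-dimethoxyphenyl]-6-methoxy-2H-chromen-2-one F3. Reduction of the lactone with DIBAL-H (CH2Cl2, −78 to 0 °C) should give (Z)-2-[3-(benzyloxy)-4,5-dimethoxyphenyl]-3-[3,4-bis(benzyloxy)-2-hydroxy-5-methoxyphenyl]prop-2-en-1-ol F4, and an intramolecular Mitsunobu etherification (PPh3, DIAD, THF, 0 °C) closes the pyran ring to 15.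

Step 5. Elimination of the Mannich base may be incomplete, the arylacetaldehyde may self-condense under the amine base, and the enal may dimerise during isolation. The fallback sets out from 8, passes through the ester oxidation level, where the methylene compound can be stored, and comes back at 10. Oxidative esterification of 8 (I2, KOH, MeOH, 0 °C) should give methyl 2-[3-(benzyloxy)-4,5-dimethoxyphenyl]acetate F5. Its α-methylenation with paraformaldehyde (K2CO3, Bu4NI cat., PhMe, 80 °C) should give methyl 2-[3-(benzyloxy)-4,5-dimethoxyphenyl]acrylate F6. DIBAL-H reduction (CH2Cl2, −78 °C) should give the bench-stable 2-[3-(benzyloxy)-4,5-dimethoxyphenyl]prop-2-en-1-ol F7. Oxidation with MnO2 (CH2Cl2, rt) just before the key step delivers 10 as a filtered solution that is used directly.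

Step 7. Hydroboration of the trisubstituted, doubly benzylic alkene may be slow, or part of the boron may be placed at C3. The fallback sets out from 15, oxidises both alkene carbons, then removes the C3 oxygen, and comes back at 18. Upjohn dihydroxylation (OsO4 cat., NMO, acetone–H2O) should give cis-(3RS,4SR)-7,8-bis(benzyloxy)-3-[3-(benzyloxy)-4,5-dimethoxyphenyl]-6-methoxychromane-3,4-diol F8. Parikh–Doering oxidation of the secondary benzylic alcohol (SO3·pyridine, DMSO, Et3N) should give 7,8-bis(benzyloxy)-3-[3-(benzyloxy)-4,5-dimethoxyphenyl]-3-hydroxy-6-methoxychroman-4-one F9. Reductive cleavage of the α-hydroxy ketone C–O bond with SmI2 (THF–MeOH, −78 °C) then gives isoflavanone 18.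

Further compounds
F1 | step 6 | 3,4-bis(benzyloxy)-2-hydroxy-5-methoxybenzaldehyde | COc1cc(C=O)c(O)c(OCc2ccccc2)c1OCc1ccccc1
F2 | step 6 | 2-[3-(benzyloxy)-4,5-dimethoxyphenyl]acetic acid | COc1cc(CC(=O)O)cc(OCc2ccccc2)c1OC
F3 | step 6 | 7,8-bis(benzyloxy)-3-[3-(benzyloxy)-4,5-dimethoxyphenyl]-6-methoxy-2H-chromen-2-one | COc1cc2cc(-c3cc(OC)c(OC)c(OCc4ccccc4)c3)c(=O)oc2c(OCc2ccccc2)c1OCc1ccccc1
F4 | step 6 | (Z)-2-[3-(benzyloxy)-4,5-dimethoxyphenyl]-3-[3,4-bis(benzyloxy)-2-hydroxy-5-methoxyphenyl]prop-2-en-1-ol | OC/C(c1cc(OC)c(OC)c(OCc2ccccc2)c1)=C\c1cc(OC)c(OCc2ccccc2)c(OCc2ccccc2)c1O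
F5 | step 5 | methyl 2-[3-(benzyloxy)-4,5-dimethoxyphenyl]acetate | COC(=O)Cc1cc(OC)c(OC)c(OCc2ccccc2)c1
F6 | step 5 | methyl 2-[3-(benzyloxy)-4,5-dimethoxyphenyl]acrylate | COC(=O)C(=C)c1cc(OC)c(OC)c(OCc2ccccc2)c1
F7 | step 5 | 2-[3-(benzyloxy)-4,5-dimethoxyphenyl]prop-2-en-1-ol | OCC(=C)c1cc(OC)c(OC)c(OCc2ccccc2)c1
F8 | step 7 | cis-(3RS,4SR)-7,8-bis(benzyloxy)-3-[3-(benzyloxy)-4,5-dimethoxyphenyl]-6-methoxychromane-3,4-diol, racemic (one enantiomer drawn) | O[C@@H]1[C@@](O)(c2cc(OC)c(OC)c(OCc3ccccc3)c2)COc2c1cc(OC)c(OCc1ccccc1)c2OCc1ccccc1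
F9 | step 7 | 7,8-bis(benzyloxy)-3-[3-(benzyloxy)-4,5-dimethoxyphenyl]-3-hydroxy-6-methoxychroman-4-one, racemic | O=C1C(O)(c2cc(OC)c(OC)c(OCc3ccccc3)c2)COc2c1cc(OC)c(OCc1ccccc1)c2OCc1ccccc1
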